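## Analysis of the target

The target is an α-arylidene-β-benzyl-γ-butyrolactone lignan. The lactone is numbered O1, C2 (carbonyl), C3, C4, C5; the exocyclic arylidene CH is C6 and the benzylic CH2 on C4 is C7. C6 carries the 3-hydroxy-4,5-dimethoxyphenyl ring and C7 the 4-hydroxy-3-methoxyphenyl (guaiacyl) ring.

There is one stereocentre, C4, of R configuration (CIP order C5 > C3 > C7 > H). There is one stereogenic alkene, C3=C6, of E geometry, with the aryl ring anti to the C2 carbonyl and syn to C4. The two elements are neighbours, because C4 is allylic to C3=C6, but neither offers a simple handle for controlling the other.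

The sensitive groups are the two free phenols and the arylidene lactone, which is a Michael acceptor, can photoisomerise and rules out hydrogenolytic deprotection. The C4–H bond is also sensitive: its removal or a 1,3-shift would give the achiral endocyclic butenolide.

The difficulty is to create an isolated stereocentre flanked by three carbon substituents of similar size (C3, C5, C7) with no second centre to relay from, and then to keep it while the arylidene is present.

The strategy rests on one feature. If C5 is raised to the ester oxidation level, C4 is its α-carbon and C7 its β-carbon. C4=C7 can therefore be the terminal methylene of an acrylate, while C2, C3 and C6 form a cinnamate. The lactone carbons plus the arylidene ring are then a 2-arylidene-3-methylenesuccinate. Adding the guaiacyl ring to C7 and a proton to C4 completes the skeleton and creates the stereocentre in one event, with C3=C6 already in place.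

## Retrosynthetic reasoning

**17 ⇒ 15 (through 16).** The acyl bond O1–C2 of the lactone and the two phenol protecting groups are cut. This leads to the γ-hydroxy tert-butyl ester 15, in which both phenols are MOM ethers. A single acid treatment should cleave the tert-butyl ester, close the five-membered lactone (16) and hydrolyse both acetals to give 17. MOM is chosen because it tolerates ylides, organolithium, tin, palladium, rhodium and hydride reagents and is removed without hydrogen.

**15 ⇒ 14.** The C5 hydroxymethyl group is traced back to a methyl ester. In the diester 14 the two carboxyl groups are deliberately different: a small, saturated methyl ester on C4 and a hindered, conjugated tert-butyl ester on C3. The forward reaction must reduce only the former, and a borohydride should do this without touching C3=C6 or C4–H.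

**14 ⇒ 8 + 13.** The C7–aryl bond and the C4–H bond are cut together. This is the only disconnection that creates the stereocentre while leaving the preformed alkene untouched, and it splits the molecule into two fragments of similar size. The forward reaction is a rhodium-catalysed conjugate addition of the arylboronic acid 13 to the methylene terminus of the diene diester 8, followed by protonation of the resulting rhodium enolate inside a chiral bisphosphine pocket. It has to add to C4=C7 and not to C3=C6, protonate at C4 and not at C6, choose one face, and avoid β-hydride elimination.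

**8 ⇒ 5 + 7.** The C3–C4 bond between the two sp2 carbons is cut. This gives the α-bromocinnamate 5 and the α-stannyl acrylate 7, to be joined by a Stille coupling. Because the coupling proceeds with retention at the alkene, the Z geometry of 5 becomes the E geometry of C3=C6. The geometry is thus fixed before the stereocentre exists and no enolate chemistry is needed on a finished lactone.

**5 ⇒ 2 + 3 (through 4); 2 ⇒ 1.** C3=C6 is cut by a Wittig disconnection. Bromination of the stabilised ylide 3 in the flask gives the bromo ylide 4, which olefinates the protected aldehyde 2. The stabilised-ylide preference puts the ester anti to the aryl ring, which is the geometry required. Aldehyde 2 is the MOM ether of the commercial phenol 1.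

**7 ⇒ 6.** The C–Sn bond is cut. Palladium-catalysed hydrostannation of the propiolate 6 delivers tin to the ester-bearing carbon in one step.

**13 ⇒ 10 ⇒ 9 (through 11 and 12).** The C–B bond is traced to a C–Br bond. Bromine–lithium exchange on the MOM ether 10 gives the aryllithium 11, which is borylated through the ate complex 12. Compound 10 is the protected form of the commercial bromophenol 9.

## Alternatives that were turned down

**Alternative 1: oxetane desymmetrisation.**
- Disconnection: the O1–C5 bond is cut, and C5 and C7 are traced back to the two enantiotopic CH2 groups of a 3-substituted oxetane, A1. Its oxetane CH sits on the α-carbon of a tert-butyl E-cinnamate.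
- Forward key step: a chiral phosphoric acid would activate the oxetane, the ester carbonyl oxygen would open one CH2 group, the tert-butyl group would leave, and the hydroxymethyl lactone A2 would form with C4 set.
- For it: the step is metal-free and catalytic, and it closes the lactone and sets C4 at once, with the arylidene geometry fixed beforehand. On these points it is as good as or better than the chosen route.
- Against it: A2 holds C7 as CH2OH, so the guaiacyl ring still has to be attached by a C(sp3)–C(sp2) coupling at a β-branched primary carbon next to a Michael acceptor. Organocopper reagents would compete for the arylidene lactone, and activation of the alcohol invites elimination. The nucleophile in the key step is a conjugated, weakly nucleophilic ester carbonyl, and A1 needs its own multistep preparation.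
- Comparison: the chosen strategy forms the C7–aryl bond and the stereocentre in the same step, so no coupling remains after the stereocentre exists.

**Alternative 2: cyclopropane lactone opening.**
- Disconnection: the C7–aryl bond is cut as in the chosen route, but the electrophile is the cyclopropane CH2 of the chiral-pool bicyclic lactone A3.
- Forward key step: the Grignard reagent made from 10, with copper catalysis, would open A3 at C7 with cleavage of the C3–C7 bond, giving the trans lactone ester A4.
- For it: C4 comes from the chiral pool, so its configuration is certain. Homoconjugate opening of doubly activated cyclopropanes by organocopper reagents is dependable, and the lactone ring is already present. On certainty of configuration and on precedent this alternative is stronger than the chosen one.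
- Against it: A4 carries an ester at C3 where the arylidene is needed. Dealkoxycarbonylation, an aldol reaction with 2, dehydration and deprotection must follow, with enolate chemistry on the lactone and E/Z control left to the last C–C bond formation.
- Comparison: the chosen strategy needs two steps after its key step instead of four or more. It has the alkene geometry secured before the stereocentre is made, and it gives either enantiomer from the same materials by changing the ligand.

**Alternative 3: Heck–Matsuda arylation.**
- Disconnection: the C6–aryl bond is cut, giving the β-benzyl α-methylene lactone A5 and the arenediazonium salt A6.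
- Forward key step: base-free palladium catalysis in an alcohol solvent would couple A5 and A6 to the protected target A7. The aryl group is delivered to C6 and the E alkene forms by syn β-hydride elimination.
- For it: the C–C bond is formed very late under mild conditions, and the two phenols are differentiated. On mildness of the last bond formation it is comparable to the chosen route.
- Against it: A5 must already contain the C4 stereocentre, so this approach does not solve the stereochemical problem. After carbopalladation the palladium sits on C3, next to C4–H. Syn elimination toward C4 would give the endocyclic butenolide and erase the stereocentre, and re-addition of the palladium hydride could move the alkene later. A6 needs an aniline that is not an obvious commercial material.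
- Comparison: the chosen strategy creates skeleton and stereocentre together and never places a metal on C3 of a finished lactone.

Key step: step 7

Assumption: whichever antipode of BINAP delivers the R diester 14 is used for the rhodium catalyst. The sense of induction for this new enolate has to be read from the product.

## Route

Step 1
Reactants: 1 3-hydroxy-4,5-dimethoxybenzaldehyde
Product: 2 3,4-dimethoxy-5-(methoxymethoxy)benzaldehyde
Conditions: MOMCl, iPr2NEt, CH2Cl2, 0 °C → rt
Reagents that add atoms: chloromethyl methyl ether, COCCl
Why: O-alkylation of the phenol (MOM ether formation) with a hindered amine base; the aldehyde is untouched and the acetal survives all later steps up to the final acid treatment.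

Step 2
Reactants: 2 3,4-dimethoxy-5-(methoxymethoxy)benzaldehyde; 3 tert-butyl (triphenylphosphoranylidene)acetate
Product: 5 tert-butyl (Z)-2-bromo-3-[3,4-dimethoxy-5-(methoxymethoxy)phenyl]prop-2-enoate, via tert-butyl bromo(triphenylphosphoranylidene)acetate 4 (not isolated)
Conditions: 3, NBS, CH2Cl2, −20 °C; then 2, −20 °C → rt
Reagents that add atoms: N-bromosuccinimide, O=C1CCC(=O)N1Br
Why: Bromination of the stabilised ylide gives a bromophosphonium salt that the succinimide anion deprotonates to the bromo ylide 4; its Wittig olefination of the aromatic aldehyde follows the stabilised-ylide preference and places the ester anti to the aryl ring, which is the Z bromoacrylate and the future E geometry of C3=C6.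

Step 3
Reactants: 6 methyl propiolate
Product: 7 methyl 2-(tributylstannyl)prop-2-enoate
Conditions: Bu3SnH (slow addition), Pd(PPh3)4 (2 mol %), THF, 0 °C → rt
Reagents that add atoms: tributyltin hydride, CCCC[SnH](CCCC)CCCC
Why: Syn hydrostannation catalysed by zerovalent palladium; with propiolate esters tin goes mainly to the ester-bearing carbon, and the minor (E)-β-stannyl isomer is removed by chromatography.

Step 4
Reactants: 5 tert-butyl (Z)-2-bromo-3-[3,4-dimethoxy-5-(methoxymethoxy)phenyl]prop-2-enoate; 7 methyl 2-(tributylstannyl)prop-2-enoate
Product: 8 1-tert-butyl 4-methyl (E)-2-[3,4-dimethoxy-5-(methoxymethoxy)benzylidene]-3-methylidenebutanedioate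
Conditions: Pd2(dba)3 (2.5 mol %), AsPh3 (20 mol %), CuI (20 mol %), BHT (trace), NMP, rt → 40 °C, dark
Reagents that add atoms: none
Why: Stille coupling; oxidative addition and reductive elimination retain the alkene geometry, so the Z bromide gives the E arylidene, and CuI speeds the transmetallation of the hindered α-stannyl acrylate; low temperature, darkness and the inhibitor protect the diene, which is used promptly.

Step 5
Reactants: 9 4-bromo-2-methoxyphenol
Product: 10 4-bromo-2-methoxy-1-(methoxymethoxy)benzene
Conditions: MOMCl, iPr2NEt, CH2Cl2, 0 °C → rt
Reagents that add atoms: chloromethyl methyl ether, COCCl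
Why: MOM ether formation on the phenol, as in step 1; the aryl bromide is inert.

Step 6
Reactants: 10 4-bromo-2-methoxy-1-(methoxymethoxy)benzene
Product: 13 [3-methoxy-4-(methoxymethoxy)phenyl]boronic acid, via aryllithium 11 (not isolated), via lithium aryl(triisopropoxy)borate 12 (not isolated)
Conditions: n-BuLi, THF, −78 °C; B(OiPr)3, −78 → 0 °C; aq. NH4Cl
Reagents that add atoms: triisopropyl borate, CC(C)OB(OC(C)C)OC(C)C; water, O
Why: Bromine–lithium exchange at −78 °C outruns ortho-lithiation directed by the MOM group; the aryllithium is trapped as the borate ate complex, which is hydrolysed under buffered conditions that leave the MOM ether intact.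

Step 7
Reactants: 8 1-tert-butyl 4-methyl (E)-2-[3,4-dimethoxy-5-(methoxymethoxy)benzylidene]-3-methylidenebutanedioate; 13 [3-methoxy-4-(methoxymethoxy)phenyl]boronic acid
Product: 14 1-tert-butyl 4-methyl (2E,3R)-2-[3,4-dimethoxy-5-(methoxymethoxy)benzylidene]-3-[3-methoxy-4-(methoxymethoxy)benzyl]butanedioate
Conditions: [Rh(OH)(binap)]2 (2.5 mol %, antipode chosen for the R diester), 13 (2 equiv), 2-methoxyphenol (1.5 equiv), 1,4-dioxane, 50 °C, dark
Reagents that add atoms: none
Why: This is a rhodium-catalysed conjugate arylation with enantioselective protonation, the reaction type established for itaconate diesters and other α-substituted acrylates. The hydroxo complex transmetallates with 13 to an aryl–rhodium species of monovalent rhodium, which inserts the 1,1-disubstituted C4=C7 acrylate unit of 8 so that the aryl group lands on the unhindered C7 and rhodium is held at C4 as an oxa-π-allyl enolate of the methyl ester. The phenol protonates this enolate at C4 and leaves a rhodium aryloxide that re-enters transmetallation, so the C7–aryl bond and the C4–H stereocentre arise in one catalytic cycle and no ring is closed. The configuration at C4 is controlled only by the BINAP ligand, which screens one face of the bound enolate during proton delivery; a cod-free catalyst is used so that no achiral diene–rhodium species can run a racemic background reaction. Chemoselectivity between the two alkenes rests on the substrate: C3=C6 is trisubstituted, β-aryl and flanked by the bulky tert-butyl ester, whereas C4=C7 is a terminal methylene activated by the small methyl ester. Protonation at C4 and not at the vinylogous position C6 (which would give the achiral tetrasubstituted butenedioate) is favoured by the kinetic preference of metal enolates for α-protonation and by the conjugation of C3=C6 with its aryl ring and ester, which α-protonation retains. Moderate temperature, no added hydroxide base and an excess of the phenol should hold back β-hydride elimination to a bis-arylidene diester and epimerisation of the allylic C4–H.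

Step 8
Reactants: 14 1-tert-butyl 4-methyl (2E,3R)-2-[3,4-dimethoxy-5-(methoxymethoxy)benzylidene]-3-[3-methoxy-4-(methoxymethoxy)benzyl]butanedioate
Product: 15 tert-butyl (2E,3R)-2-[3,4-dimethoxy-5-(methoxymethoxy)benzylidene]-3-(hydroxymethyl)-4-[3-methoxy-4-(methoxymethoxy)phenyl]butanoate
Conditions: LiBH4, THF, 0 °C → rt
Reagents that add atoms: none
Why: Chemoselective ester reduction; LiBH4 attacks the saturated methyl ester much faster than the hindered, conjugated tert-butyl enoate and does not reduce the trisubstituted alkene, and any alkoxide that already closes onto the tert-butyl ester gives 16, which converges in step 9.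

Step 9
Reactants: 15 tert-butyl (2E,3R)-2-[3,4-dimethoxy-5-(methoxymethoxy)benzylidene]-3-(hydroxymethyl)-4-[3-methoxy-4-(methoxymethoxy)phenyl]butanoate
Product: 17 (3E,4R)-3-(3-hydroxy-4,5-dimethoxybenzylidene)-4-(4-hydroxy-3-methoxybenzyl)dihydrofuran-2(3H)-one, via bis-MOM lactone 16 (not isolated)
Conditions: TFA/CH2Cl2/H2O (10:10:1), 0 °C → rt, dark
Reagents that add atoms: none
Why: Acidolysis; the tert-butyl ester is cleaved by alkyl–oxygen fission and the γ-hydroxy acid closes to the five-membered lactone by 5-exo-trig acyl substitution, while the aqueous acid hydrolyses both aryl MOM acetals; no base is present, so C4 and the thermodynamically favoured E alkene are kept.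

## Compound list

1 | 3-hydroxy-4,5-dimethoxybenzaldehyde | COc1cc(C=O)cc(O)c1OC | starting material
2 | 3,4-dimethoxy-5-(methoxymethoxy)benzaldehyde | COCOc1cc(C=O)cc(OC)c1OC | intermediate
3 | tert-butyl (triphenylphosphoranylidene)acetate | CC(C)(C)OC(=O)C=P(c1ccccc1)(c1ccccc1)c1ccccc1 | starting material
4 | tert-butyl bromo(triphenylphosphoranylidene)acetate | CC(C)(C)OC(=O)C(Br)=P(c1ccccc1)(c1ccccc1)c1ccccc1 | intermediate (not isolated)
5 | tert-butyl (Z)-2-bromo-3-[3,4-dimethoxy-5-(methoxymethoxy)phenyl]prop-2-enoate | COCOc1cc(/C=C(\Br)C(=O)OC(C)(C)C)cc(OC)c1OC | intermediate
6 | methyl propiolate | C#CC(=O)OC | starting material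
7 | methyl 2-(tributylstannyl)prop-2-enoate | C=C(C(=O)OC)[Sn](CCCC)(CCCC)CCCC | intermediate
8 | 1-tert-butyl 4-methyl (E)-2-[3,4-dimethoxy-5-(methoxymethoxy)benzylidene]-3-methylidenebutanedioate | COC(=O)C(=C)/C(=C\c1cc(OCOC)c(OC)c(OC)c1)C(=O)OC(C)(C)C | intermediate
9 | 4-bromo-2-methoxyphenol | COc1cc(Br)ccc1O | starting material
10 | 4-bromo-2-methoxy-1-(methoxymethoxy)benzene | COCOc1ccc(Br)cc1OC | intermediate
11 | [3-methoxy-4-(methoxymethoxy)phenyl]lithium | [Li]c1ccc(OCOC)c(OC)c1 | intermediate (not isolated)
12 | lithium [3-methoxy-4-(methoxymethoxy)phenyl]tri(propan-2-yloxy)borate | [Li+].COCOc1ccc([B-](OC(C)C)(OC(C)C)OC(C)C)cc1OC | intermediate (not isolated)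
13 | [3-methoxy-4-(methoxymethoxy)phenyl]boronic acid | COCOc1ccc(B(O)O)cc1OC | intermediate
14 | 1-tert-butyl 4-methyl (2E,3R)-2-[3,4-dimethoxy-5-(methoxymethoxy)benzylidene]-3-[3-methoxy-4-(methoxymethoxy)benzyl]butanedioate | COc1cc(C[C@@H](C(=O)OC)/C(=C\c2cc(OCOC)c(OC)c(OC)c2)C(=O)OC(C)(C)C)ccc1OCOC | intermediate
15 | tert-butyl (2E,3R)-2-[3,4-dimethoxy-5-(methoxymethoxy)benzylidene]-3-(hydroxymethyl)-4-[3-methoxy-4-(methoxymethoxy)phenyl]butanoate | COc1cc(C[C@@H](CO)/C(=C\c2cc(OCOC)c(OC)c(OC)c2)C(=O)OC(C)(C)C)ccc1OCOC | intermediate
16 | (3E,4R)-3-[3,4-dimethoxy-5-(methoxymethoxy)benzylidene]-4-[3-methoxy-4-(methoxymethoxy)benzyl]dihydrofuran-2(3H)-one | COCOc1ccc(C[C@H]2COC(=O)/C2=C/c2cc(OCOC)c(OC)c(OC)c2)cc1OC | intermediate (not isolated)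
17 | (3E,4R)-3-(3-hydroxy-4,5-dimethoxybenzylidene)-4-(4-hydroxy-3-methoxybenzyl)dihydrofuran-2(3H)-one | COc1cc(C[C@H]2COC(=O)/C2=C/c2cc(O)c(OC)c(OC)c2)ccc1O | target

## Step count and risk

Total: 9 steps. Longest linear sequence: 6 steps (steps 1, 2, 4, 7, 8, 9, from 1). Steps 3, 5 and 6 are side branches.

**Step 7 (key step).**
- What may go wrong: poor facial selectivity in the protonation, because the α-substituent of this enolate is a large arylidene ester unlike the known itaconate cases. The dienolate may be protonated at C6, or the product isomerised by base to the conjugated tetrasubstituted diester. The rhodium may be sequestered by the 1,3-diene, 8 may dimerise thermally, and the electron-rich 13 may protodeboronate.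
- Fallback: this abandons the conjugate addition and sets C4 by asymmetric hydrogenation. It sets out from 10 and returns at 16.
 - Compound 10 is lithiated as in step 6 (through 11) and formylated with DMF to 3-methoxy-4-(methoxymethoxy)benzaldehyde F1.
 - Stobbe condensation of F1 with dimethyl succinate (NaOMe, MeOH, reflux) should give the E half-ester, (E)-3-(methoxycarbonyl)-4-[3-methoxy-4-(methoxymethoxy)phenyl]but-3-enoic acid F2.
 - Hydrogenation of F2 (H2, [Rh(cod)2]BF4 with a chiral bisphosphine of the DuPhos type, antipode chosen for the R acid) should give (R)-3-(methoxycarbonyl)-4-[3-methoxy-4-(methoxymethoxy)phenyl]butanoic acid F3.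
 - Reduction of the ester in the potassium carboxylate of F3 with Ca(BH4)2 (from NaBH4 and CaCl2 in ethanol), then mild acidification, should close (R)-4-[3-methoxy-4-(methoxymethoxy)benzyl]dihydrofuran-2(3H)-one F4.
 - The lithium enolate of F4 (LiN(iPr)2, THF, −78 °C) is added to 2 to give the trans aldol adduct, (4R)-3-{[3,4-dimethoxy-5-(methoxymethoxy)phenyl](hydroxy)methyl}-4-[3-methoxy-4-(methoxymethoxy)benzyl]dihydrofuran-2(3H)-one F5, as a mixture of carbinol epimers.
 - Mesylation of F5 and elimination with DBU should give the E arylidene lactone 16, which the acid of step 9 converts into 17.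

**Step 4.**
- What may go wrong: slow transmetallation between two hindered, electron-poor partners, leading to protodestannylation and homocoupling, and Diels–Alder dimerisation or polymerisation of the diene during reaction and purification.
- Fallback: this makes C3=C6 and C4=C7 by olefination and methylenation in place of cross-coupling. It sets out from 2 and returns at 8.
 - tert-Butyl diethylphosphonoacetate is alkylated with methyl bromoacetate (NaH, THF) to 1-tert-butyl 4-methyl 2-(diethoxyphosphoryl)butanedioate F6.
 - Horner–Wadsworth–Emmons reaction of F6 with 2 should give 1-tert-butyl 4-methyl (E)-2-[3,4-dimethoxy-5-(methoxymethoxy)benzylidene]butanedioate F7.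
 - Deprotonation at C4 (LiN(SiMe3)2, THF, −78 °C) and trapping with dimethyl(methylidene)ammonium iodide should give the racemic Mannich base, 1-tert-butyl 4-methyl (E)-2-[3,4-dimethoxy-5-(methoxymethoxy)benzylidene]-3-[(dimethylamino)methyl]butanedioate F8.
 - N-Methylation of F8 with MeI and elimination with DBU at room temperature should release 8 just before use.

**Step 8.**
- What may go wrong: loss of chemoselectivity (attack on the tert-butyl enoate or conjugate reduction) and epimerisation at C4 by basic alkoxyborohydride species, since C4–H is both α to an ester and allylic.
- Fallback: this replaces direct hydride reduction of the ester by hydrolysis and acid-selective reduction. It sets out from 14 and returns at 15.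
 - The methyl ester of 14 is cleaved selectively and without strong base by Me3SnOH in 1,2-dichloroethane at 80 °C to (2R,3E)-3-(tert-butoxycarbonyl)-4-[3,4-dimethoxy-5-(methoxymethoxy)phenyl]-2-[3-methoxy-4-(methoxymethoxy)benzyl]but-3-enoic acid F9.
 - BH3·SMe2 in THF at 0 °C, which reduces carboxylic acids faster than esters and is not basic, should convert F9 into 15.

**Step 9.**
- What may go wrong: alkylation of the two electron-rich phenol rings by the tert-butyl cation and by formaldehyde or the methoxymethyl cation, and acid-promoted E/Z equilibration or exocyclic-to-endocyclic alkene migration on long exposure.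
- Fallback: this separates ring closure from deprotection and traps the acetal fragment. It sets out from 15 and returns at 17 and makes no new compound.
 - Compound 15 is lactonised without acid by a catalytic amount of KOtBu in THF at 0 °C (alkoxide transesterification onto the tert-butyl ester), and 16 is isolated.
 - The two MOM ethers of 16 are removed with HCl in methanol (from acetyl chloride) at 0 °C → rt, where the solvent captures the methoxymethyl cation as the dimethyl acetal, to give 17.

## Further compounds

F1 | step 7 | 3-methoxy-4-(methoxymethoxy)benzaldehyde | COCOc1ccc(C=O)cc1OC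
F2 | step 7 | (E)-3-(methoxycarbonyl)-4-[3-methoxy-4-(methoxymethoxy)phenyl]but-3-enoic acid | COC(=O)/C(CC(=O)O)=C/c1ccc(OCOC)c(OC)c1
F3 | step 7 | (R)-3-(methoxycarbonyl)-4-[3-methoxy-4-(methoxymethoxy)phenyl]butanoic acid | COc1cc(C[C@H](CC(=O)O)C(=O)OC)ccc1OCOC
F4 | step 7 | (R)-4-[3-methoxy-4-(methoxymethoxy)benzyl]dihydrofuran-2(3H)-one | COc1cc(C[C@H]2COC(=O)C2)ccc1OCOC
F5 | step 7 | (4R)-3-{[3,4-dimethoxy-5-(methoxymethoxy)phenyl](hydroxy)methyl}-4-[3-methoxy-4-(methoxymethoxy)benzyl]dihydrofuran-2(3H)-one, 3,4-trans, carbinol epimers | COc1cc(C[C@H]2COC(=O)[C@@H]2C(O)c2cc(OCOC)c(OC)c(OC)c2)ccc1OCOC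
F6 | step 4 | 1-tert-butyl 4-methyl 2-(diethoxyphosphoryl)butanedioate | CCOP(=O)(OCC)C(CC(=O)OC)C(=O)OC(C)(C)C
F7 | step 4 | 1-tert-butyl 4-methyl (E)-2-[3,4-dimethoxy-5-(methoxymethoxy)benzylidene]butanedioate | COC(=O)C/C(=C\c1cc(OCOC)c(OC)c(OC)c1)C(=O)OC(C)(C)C
F8 | step 4 | 1-tert-butyl 4-methyl (E)-2-[3,4-dimethoxy-5-(methoxymethoxy)benzylidene]-3-[(dimethylamino)methyl]butanedioate, racemic | COC(=O)C(CN(C)C)/C(=C\c1cc(OCOC)c(OC)c(OC)c1)C(=O)OC(C)(C)C
F9 | step 8 | (2R,3E)-3-(tert-butoxycarbonyl)-4-[3,4-dimethoxy-5-(methoxymethoxy)phenyl]-2-[3-methoxy-4-(methoxymethoxy)benzyl]but-3-enoic acid | COc1cc(C[C@@H](C(=O)O)/C(=C\c2cc(OCOC)c(OC)c(OC)c2)C(=O)OC(C)(C)C)ccc1OCOC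
F0 | step 9 | none | none
A1 | alternative 1 | tert-butyl (E)-3-[3-(tert-butyldimethylsilyloxy)-4,5-dimethoxyphenyl]-2-(oxetan-3-yl)prop-2-enoate | CC(C)(C)OC(=O)/C(=C/c1cc(O[Si](C)(C)C(C)(C)C)c(OC)c(OC)c1)C1COC1
A2 | alternative 1 | (3E,4S)-3-[3-(tert-butyldimethylsilyloxy)-4,5-dimethoxybenzylidene]-4-(hydroxymethyl)dihydrofuran-2(3H)-one | OC[C@H]1COC(=O)/C1=C/c1cc(O[Si](C)(C)C(C)(C)C)c(OC)c(OC)c1
A3 | alternative 2 | methyl (1S,5R)-2-oxo-3-oxabicyclo[3.1.0]hexane-1-carboxylate | C1[C@H]2COC(=O)[C@@]12C(=O)OC
A4 | alternative 2 | methyl trans-(4R)-4-[3-methoxy-4-(methoxymethoxy)benzyl]-2-oxotetrahydrofuran-3-carboxylate | COc1cc(C[C@H]2COC(=O)[C@@H]2C(=O)OC)ccc1OCOC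
A5 | alternative 3 | (R)-4-[3-methoxy-4-(methoxymethoxy)benzyl]-3-methylidenedihydrofuran-2(3H)-one | COc1cc(C[C@H]2COC(=O)C2=C)ccc1OCOC
A6 | alternative 3 | 3-acetoxy-4,5-dimethoxybenzenediazonium tetrafluoroborate | CC(=O)Oc1cc([N+]#N)cc(OC)c1OC.F[B-](F)(F)F
A7 | alternative 3 | (3E,4R)-3-(3-acetoxy-4,5-dimethoxybenzylidene)-4-[3-methoxy-4-(methoxymethoxy)benzyl]dihydrofuran-2(3H)-one | COc1cc(C[C@H]2COC(=O)/C2=C/c2cc(OC(C)=O)c(OC)c(OC)c2)ccc1OCOC
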